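## Retrosynthetic overview
1. Last bond: C3 (lactam)–C2 (dienone). It is made by an enantioselective Mannich-type amidoalkylation of the free vinylogous acid with the N-acylimine released from a 3-hydroxyisoindolinone. This sets the only stereocentre.
2. Key step: the dienone ring comes from a one-carbon ring expansion of 4-methyl-5,5-diprenylcyclopent-3-ene-1,2-dione (ionic 1,2-acyl shift with loss of N2). The inserted carbon becomes the nucleophilic C2.
3. The cyclopentenedione comes from 3-methylcyclopent-2-enone by deconjugative gem-diprenylation, then α-oximation and transoximation at the only enolisable CH2.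
4. The hydroxylactam comes from anisole by two directed lithiations in one flask (formyl carbon, then carbamoyl carbon). The lactam ring closes on work-up.
5. Ring order: the bought five-membered carbocycle is expanded to the six-membered dienone; the bought arene gains the lactam ring; the two halves are joined last.

Assumption: the SMILES descriptor corresponds to (S) at C3 of the isoindolinone (priorities N > dienone C > aryl C > H). The enantiomer of the acid in step 5 is chosen to deliver this sense, as checked by analysis.

## Route

Step 1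
Reactants: 1 3-methylcyclopent-2-en-1-one; 2 1-bromo-3-methylbut-2-ene (prenyl bromide, 2.05 equiv)
Product: 4 3-methyl-2,2-bis(3-methylbut-2-en-1-yl)cyclopent-3-en-1-one, via monoprenyl enone 3 (not isolated)
Conditions: KOt-Bu (2.2 equiv), t-BuOH/THF, 0 °C to rt, slow addition of 2
Reagents that add atoms: none
Why: Conia-type deconjugative α,α-dialkylation, in which the thermodynamic extended dienolate alkylates at C2 both times and the second alkylation leaves the ring alkene out of conjugation (C3=C4), while limiting 2 to two equivalents holds back attack at C5; no stereocentre is formed.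

Step 2
Reactants: 4 3-methyl-2,2-bis(3-methylbut-2-en-1-yl)cyclopent-3-en-1-one
Product: 6 4-methyl-5,5-bis(3-methylbut-2-en-1-yl)cyclopent-3-ene-1,2-dione, via oximino ketone 5 (not isolated)
Conditions: KOt-Bu (1.2 equiv), isopentyl nitrite (1.3 equiv), THF, −20 to 0 °C; then 37% aq. HCHO (10 equiv), 1 M HCl, THF, rt
Reagents that add atoms: isopentyl nitrite CC(C)CCON=O (N and O of 5); water O (new carbonyl oxygen of 6)
Why: Base-mediated α-oximation with an alkyl nitrite hits the only enolisable carbon (α-keto and allylic) by enolate chemistry that ignores the prenyl alkenes, and acid-catalysed transoximation to excess formaldehyde frees the non-enolisable 1,2-dione under dilute acid at rt that the prenyl groups tolerate.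

Step 3
Reactants: 6 4-methyl-5,5-bis(3-methylbut-2-en-1-yl)cyclopent-3-ene-1,2-dione
Product: 8 3-hydroxy-5-methyl-6,6-bis(3-methylbut-2-en-1-yl)cyclohexa-2,4-dien-1-one (enol of the cyclohex-4-ene-1,3-dione), via silyl dienol ether 7 (not isolated)
Conditions: Me3SiCHN2 (1.1 equiv), Sc(OTf)3 (10 mol %), CH2Cl2, −78 to −20 °C; then 10% aq. citric acid, THF, rt
Reagents that add atoms: (trimethylsilyl)diazomethane C[Si](C)(C)C=[N+]=[N-]
Why: Proposed new method: Sc(OTf)3-catalysed insertion of the Me3SiCHN2 carbon into the OC–CO bond of a non-enolisable cyclopent-3-ene-1,2-dione, not yet shown on this kind of substrate; the s-cis dione chelates scandium, the diazo carbon adds to a carbonyl, and the scandium alkoxide expels N2 while the neighbouring acyl carbon makes the 1,2-shift (a stepwise ionic ring expansion); the acyl group is preferred over the vinyl or quaternary alkyl carbon because only its shift gives a 1,3-dione and keeps the enone conjugated, so attack at either carbonyl ends in the same ring; a 1,3 C-to-O silyl shift then gives 7, mild acid hydrolyses it to 8, and the β,β-disubstituted enone is too hindered for dipolar cycloaddition; the closest known reaction types are the Lewis-acid diazoalkane–ketone homologation (Büchner–Curtius–Schlotterbeck, Tiffeneau–Demjanov type) and the acyl-shift enlargement of cyclobutene-1,2-diones by diazo esters; no stereocentre is formed.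

Step 4
Reactants: 9 anisole
Product: 14 3-hydroxy-4-methoxy-2,3-dihydro-1H-isoindol-1-one (racemic hemiaminal), via 2-lithioanisole 10 (not isolated), via lithium amino alkoxide 11 (not isolated), via ring-lithiated amino alkoxide 12 (not isolated), via 2-formyl-3-methoxybenzamide 13 (not isolated)
Conditions: n-BuLi (1.1 equiv), TMEDA, Et2O, 0 °C to rt; Me2NCH2CH2N(Me)CHO (1.1 equiv), THF, −40 to 0 °C; n-BuLi (2.5 equiv), −20 °C, 16 h; Me3SiNCO (4 equiv), −78 °C to rt; 1 M HCl
Reagents that add atoms: N-formyl-N,N',N'-trimethylethylenediamine CN(C)CCN(C)C=O (CH–O of C3); trimethylsilyl isocyanate C[Si](C)(C)N=C=O (C1, its O and N); n-butyllithium [Li]CCCC (Li of 10 to 12 only)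
Why: Directed ortho-metalation is used twice: OMe directs the first lithiation, the formamide turns 10 into the chelating α-amino alkoxide 11 (Comins method), whose diamine arm outcompetes OMe and sends the second lithiation to the other ortho position of the masked aldehyde; Me3SiNCO converts the aryllithium into the primary amide, and the aldehyde 13 freed on work-up closes by itself to the hemiaminal lactam, whose racemic carbon is erased in step 5.

Step 5
Reactants: 8 3-hydroxy-5-methyl-6,6-bis(3-methylbut-2-en-1-yl)cyclohexa-2,4-dien-1-one; 14 3-hydroxy-4-methoxy-2,3-dihydro-1H-isoindol-1-one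
Product: 16 (3S)-3-[2-hydroxy-4-methyl-5,5-bis(3-methylbut-2-en-1-yl)-6-oxocyclohexa-1,3-dien-1-yl]-4-methoxy-2,3-dihydro-1H-isoindol-1-one (target), via acylimine 15 (not isolated)
Conditions: 3,3'-bis(2,4,6-triisopropylphenyl)-1,1'-binaphthyl-2,2'-diyl hydrogen phosphate (10 mol %, antipode giving 16), 4 Å molecular sieves, CH2Cl2, 0 °C
Reagents that add atoms: none
Why: Chiral phosphoric acid catalysed Mannich-type amidoalkylation, in which the acid dehydrates 14 (ionisation is helped by the ortho OMe) to acylimine 15 and binds it through P–OH···N while P=O holds the enol O–H of 8, so that C2 of 8 is delivered to the Re face of C3 of 15 inside the chiral pocket and gives the (S) centre; the weak acid and low temperature spare the prenyl groups.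

## Compound list
1 | 3-methylcyclopent-2-en-1-one | CC1=CC(=O)CC1 | starting material
2 | 1-bromo-3-methylbut-2-ene (prenyl bromide) | CC(C)=CCBr | starting material
3 | 3-methyl-2-(3-methylbut-2-en-1-yl)cyclopent-2-en-1-one | CC1=C(CC=C(C)C)C(=O)CC1 | intermediate (not isolated)
4 | 3-methyl-2,2-bis(3-methylbut-2-en-1-yl)cyclopent-3-en-1-one | CC1=CCC(=O)C1(CC=C(C)C)CC=C(C)C | intermediate
5 | 5-(hydroxyimino)-3-methyl-2,2-bis(3-methylbut-2-en-1-yl)cyclopent-3-en-1-one | CC1=CC(=NO)C(=O)C1(CC=C(C)C)CC=C(C)C | intermediate (not isolated)
6 | 4-methyl-5,5-bis(3-methylbut-2-en-1-yl)cyclopent-3-ene-1,2-dione | CC1=CC(=O)C(=O)C1(CC=C(C)C)CC=C(C)C | intermediate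
7 | 5-methyl-6,6-bis(3-methylbut-2-en-1-yl)-3-(trimethylsilyloxy)cyclohexa-2,4-dien-1-one | C[Si](C)(C)OC1=CC(=O)C(CC=C(C)C)(CC=C(C)C)C(C)=C1 | intermediate (not isolated)
8 | 3-hydroxy-5-methyl-6,6-bis(3-methylbut-2-en-1-yl)cyclohexa-2,4-dien-1-one | OC1=CC(=O)C(CC=C(C)C)(CC=C(C)C)C(C)=C1 | intermediate
9 | anisole | COc1ccccc1 | starting material
10 | 2-lithioanisole | COc1ccccc1[Li] | intermediate (not isolated)
11 | lithium [2-(dimethylamino)ethyl](methyl)amino(2-methoxyphenyl)methoxide (racemic) | COc1ccccc1C(O[Li])N(C)CCN(C)C | intermediate (not isolated)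
12 | 6-lithio derivative of 11 (racemic) | COc1cccc([Li])c1C(O[Li])N(C)CCN(C)C | intermediate (not isolated)
13 | 2-formyl-3-methoxybenzamide | COc1cccc(C(N)=O)c1C=O | intermediate (not isolated)
14 | 3-hydroxy-4-methoxy-2,3-dihydro-1H-isoindol-1-one (racemic) | COc1cccc2c1C(O)NC2=O | intermediate
15 | 4-methoxy-1H-isoindol-1-one (N-acylimine) | COc1cccc2c1C=NC2=O | intermediate (not isolated)
16 | (3S)-3-[2-hydroxy-4-methyl-5,5-bis(3-methylbut-2-en-1-yl)-6-oxocyclohexa-1,3-dien-1-yl]-4-methoxy-2,3-dihydro-1H-isoindol-1-one | COc1cccc2c1[C@@H](C1=C(O)C=C(C)C(CC=C(C)C)(CC=C(C)C)C1=O)NC2=O | target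

## Count and risks
Total step count: 5. Longest linear sequence: 4 (steps 1, 2, 3, 5).

Step 3 (the new step). The vinyl carbon may shift instead of the acyl carbon, which would give the isomeric six-membered 1,2-dione. The adduct may also close to a spiro-epoxide. The fallback uses known chemistry, sets out from 6 and comes back at 8. Allyl diazoacetate is deprotonated with LiN(i-Pr)2 (THF, −78 °C) and adds to the less hindered carbonyl of 6 to give the α-diazo-β-hydroxy ester F1. Rh2(OAc)4 (1 mol %, CH2Cl2, rt) then releases N2 and drives the carbenoid 1,2-acyl shift to the ring-expanded allyl ester F2. Pd(PPh3)4 with morpholine (THF, rt) removes the allyl group, and the β-keto acid loses CO2 to give 8.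

Step 4. The second lithiation may be incomplete or go next to OMe, and excess n-BuLi consumes Me3SiNCO. The fallback sets out from 9 and comes back at 14. It separates the events and brings in nitrogen by ammonolysis instead of an isocyanate. Lithiation of 9 (n-BuLi, TMEDA) and DMF give isolated 2-methoxybenzaldehyde F3. LiN(Me)CH2CH2NMe2, then n-BuLi, then ClCO2Me and acid work-up give methyl 2-formyl-3-methoxybenzoate F4, whose regiochemistry can be checked at this stage. NH3 in MeOH (7 M, rt) adds to the aldehyde and closes onto the ester to give 14.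

Step 5. The ee may be modest, either from background catalysis by the acidic 8 or from reversible retro-Mannich ionisation of the product. The enol may also cyclise onto a prenyl group. The fallback sets out from 8 and 14 and comes back at 16. It replaces asymmetric catalysis by resolution. p-Toluenesulfonic acid monohydrate (5 mol %, CH2Cl2, rt) gives the racemate F5 by classical N-acyliminium amidoalkylation. Preparative chiral SFC on an amylose tris(3,5-dimethylphenylcarbamate) phase then gives 16 and the (R)-enantiomer F6. F6 is re-equilibrated to F5 with the same acid and recycled.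

## Further compounds
F1 | step 3 | allyl 2-diazo-2-[1-hydroxy-3-methyl-4,4-bis(3-methylbut-2-en-1-yl)-5-oxocyclopent-2-en-1-yl]acetate (racemic) | O=C1C(O)(C(=[N+]=[N-])C(=O)OCC=C)C=C(C)C1(CC=C(C)C)CC=C(C)C
F2 | step 3 | allyl 2-hydroxy-4-methyl-5,5-bis(3-methylbut-2-en-1-yl)-6-oxocyclohexa-1,3-diene-1-carboxylate | C=CCOC(=O)C1=C(O)C=C(C)C(CC=C(C)C)(CC=C(C)C)C1=O
F3 | step 4 | 2-methoxybenzaldehyde | COc1ccccc1C=O
F4 | step 4 | methyl 2-formyl-3-methoxybenzoate | COc1cccc(C(=O)OC)c1C=O
F5 | step 5 | racemic 3-[2-hydroxy-4-methyl-5,5-bis(3-methylbut-2-en-1-yl)-6-oxocyclohexa-1,3-dien-1-yl]-4-methoxy-2,3-dihydro-1H-isoindol-1-one | COc1cccc2c1C(C1=C(O)C=C(C)C(CC=C(C)C)(CC=C(C)C)C1=O)NC2=O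
F6 | step 5 | (3R)-enantiomer of 16 | COc1cccc2c1[C@H](C1=C(O)C=C(C)C(CC=C(C)C)(CC=C(C)C)C1=O)NC2=O
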